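**Plan**

Numbering (chamigrene): ring A is C6(spiro)–C7(=C14H2)–C8H2–C9H2–C10H(Br)–C11Me2; ring B is C6–C1H=C2H–C3(=C15HBr)–C4H2–C5H2. The target is (6S,10R), with Br on C15 cis to C2 (Z).
Retrosynthesis: cut C3=C15 (Wittig) to an enone; return C4–C5 to the cross-conjugated spirodienone, in which C6 is prochiral; cut C6–C7 and C8–C9 of ring A together to an anisole-bearing bromo triflate and propyne; then C10–Br/C9–O to an aldehyde, and aryl–C11 to anisole and methyl 3-methylbut-2-enoate.
Forward: ring B is carried as a para-substituted anisole; the C11–C10–C9 chain is attached and brominated; ring A and the spiro carbon are closed in one telescoped operation; ring B is then half-reduced and the bromomethylidene is added last.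
Enabling feature: C7(=C14H2)–C8H2 is a propargyl unit (C8 nucleophilic, C7 π-electrophilic once a metal binds the alkyne), and C3 lies para to C6 in ring B, so C6 is the ipso carbon of a latent 4-alkylanisole and can attack C7 with dearomatisation.
Stereochemistry: C10 comes from a catalyst-controlled α-bromination before ring A exists, so no substitution at the neopentyl carbon is ever needed; C6 comes from an ene-reductase desymmetrisation of the dienone; the C3=C15 geometry comes from the Wittig step.

Key step: step 5

**Route**

Step 1
Reactants: 1 anisole; 2 methyl 3-methylbut-2-enoate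
Product: 3 methyl 3-(4-methoxyphenyl)-3-methylbutanoate
Conditions: AlCl3 (1.3 equiv), excess 1, CH2Cl2, 0 to 23 °C
Reagents that add atoms: none
Why: Friedel–Crafts alkylation in its conjugate (hydroarylation) form: AlCl3 activates the ester, C11 becomes a tertiary cationic centre and the bulky electrophile is taken up para to OMe, which makes the aryl–C11 bond and the gem-dimethyl quaternary carbon without any stereocentre.

Step 2
Reactants: 3 methyl 3-(4-methoxyphenyl)-3-methylbutanoate
Product: 4 3-(4-methoxyphenyl)-3-methylbutanal
Conditions: i-Bu2AlH (1.05 equiv), CH2Cl2, −78 °C; MeOH quench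
Reagents that add atoms: none
Why: Partial reduction of an ester with i-Bu2AlH: the tetrahedral aluminium hemiacetal is stable at −78 °C and should release the aldehyde only on work-up, with no stereocentre involved.

Step 3
Reactants: 4 3-(4-methoxyphenyl)-3-methylbutanal
Product: 6 (2S)-2-bromo-3-(4-methoxyphenyl)-3-methylbutan-1-ol, via bromo aldehyde 5 (not isolated)
Conditions: (2R,5R)-2,5-diphenylpyrrolidine (20 mol%), 4,4-dibromo-2,6-di-tert-butylcyclohexa-2,5-dien-1-one (1.1 equiv), PhCO2H (20 mol%), H2O, CH2Cl2/pentane, −40 °C; then NaBH4, MeOH, −40 to 0 °C
Reagents that add atoms: 4,4-dibromo-2,6-di-tert-butylcyclohexa-2,5-dien-1-one, O=C1C(C(C)(C)C)=CC(Br)(Br)C=C1C(C)(C)C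
Why: Enamine organocatalysis (asymmetric α-bromination of an aldehyde) followed by borohydride reduction in the same flask: the C2-symmetric amine forms the (E)-enamine of 4, one phenyl group blocks one face of C10 so that the mild Br+ donor is delivered to the other, which by the accepted facial model should give the (2S) bromide (the (2S,5S) amine would be used if alcohol 6 proves to have the opposite sense), and NaBH4 removes the configurationally labile aldehyde before it can racemise.

Step 4
Reactants: 6 (2S)-2-bromo-3-(4-methoxyphenyl)-3-methylbutan-1-ol
Product: 7 (2S)-2-bromo-3-(4-methoxyphenyl)-3-methylbutyl trifluoromethanesulfonate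
Conditions: (CF3SO2)2O (1.1 equiv), 2,6-lutidine, CH2Cl2, −78 °C; cold filtration through silica, used at once
Reagents that add atoms: trifluoromethanesulfonic anhydride, O=S(=O)(OS(=O)(=O)C(F)(F)F)C(F)(F)F
Why: O-Sulfonylation of a primary alcohol: only the C9–O bond changes, the hindered base and low temperature should suppress epoxide closure and ionisation with bromine or aryl participation, and C10 keeps its configuration.

Step 5
Reactants: 7 (2S)-2-bromo-3-(4-methoxyphenyl)-3-methylbutyl trifluoromethanesulfonate; 8 propyne
Product: 10 (10R)-10-bromo-11,11-dimethyl-7-methylidenespiro[5.5]undeca-1,4-dien-3-one, via alkyne 9 (not isolated)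
Conditions: 8, n-BuLi (2 equiv per 8), Et2O/hexane, −78 to 0 °C; then 7, −78 to −40 °C; NH4Cl (aq), solvent exchange without purification; then [Au(NCMe){P(t-Bu)2(biphenyl-2-yl)}]SbF6 (5 mol%), H2O (3 equiv), CH2Cl2, 23 °C
Reagents that add atoms: water, O
Why: The propargylic carbanion of 1,3-dilithiopropyne displaces the primary triflate (SN2 at C9) to make C8–C9 and give alkyne 9; the cationic gold complex then binds the terminal alkyne, the anisole ipso carbon C6 attacks the internal alkyne carbon C7 anti to gold to make C6–C7, protodeauration leaves the C7=C14 methylidene, and water adds to the O-methyl oxocarbenium ion with loss of methanol to give the cross-conjugated dienone. The closest known reaction types are the alkylation of propargyl dianion with primary sulfonates and halides and the gold-catalysed dearomative ipso-cyclisation of 4-oxygenated aryl alkynes to spirocyclohexadienones. Ring A closes in the 6-exo-dig mode, helped by the gem-dimethyl group at C11 (Thorpe–Ingold effect). No new stereocentre arises: C6 becomes a prochiral spiro carbon, and the C10 configuration is carried through because neither event takes place at C10. The selectivities needed are substitution over elimination at C9 (triflate leaving group, low temperature), Markovnikov attack at C7 (terminal alkyne) and ipso over ortho attack (only C6 is para to OMe, and ortho attack would need a seven-membered ring); a silver-free gold salt is used so that the C10–Br bond is not ionised with aryl participation.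

Step 6
Reactants: 10 (10R)-10-bromo-11,11-dimethyl-7-methylidenespiro[5.5]undeca-1,4-dien-3-one
Product: 11 (6S,10R)-10-bromo-11,11-dimethyl-7-methylidenespiro[5.5]undec-1-en-3-one
Conditions: ene-reductase of the Old Yellow Enzyme family (flavin-dependent; the panel member that reduces the enone arm trans to Br), NADP+ (cat.), D-glucose, glucose dehydrogenase, KH2PO4/K2HPO4 buffer pH 7.0, DMSO (10% v/v), 30 °C
Reagents that add atoms: none
Why: Ene-reductase-catalysed asymmetric reduction of an activated C=C bond, used as a desymmetrisation of a 4,4-disubstituted cyclohexa-2,5-dienone: reduced flavin delivers hydride to C5 and an active-site acid protonates C4 in only one of the two enone arms, the enzyme being chosen so that the arm trans to Br is reduced, which turns the prochiral spiro carbon into (6S) under enzyme control, while the 4,4-disubstituted enone product is expected to be a much poorer substrate.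

Step 7
Reactants: 11 (6S,10R)-10-bromo-11,11-dimethyl-7-methylidenespiro[5.5]undec-1-en-3-one
Product: 12 (6S,10R)-10-bromo-3-[(Z)-bromomethylidene]-11,11-dimethyl-7-methylidenespiro[5.5]undec-1-ene
Conditions: Ph3P(CH2Br)Br (1.5 equiv), NaN(SiMe3)2 (1.4 equiv), THF, −78 °C; then 11, −78 to 0 °C
Reagents that add atoms: (bromomethyl)triphenylphosphonium bromide, BrC[P+](c1ccccc1)(c1ccccc1)c1ccccc1.[Br-]
Why: Wittig bromomethylenation: the ylide Ph3P=CHBr adds 1,2 to the enone carbonyl and the oxaphosphetane collapses to the C3=C15 bond, bromine being expected to end on the side of the flat vinylic C2–H and not on that of the C4 methylene, which is the required (Z) geometry, while the equatorial neopentyl C10–Br has no anti-periplanar hydrogen for elimination and is closed to substitution.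

**Compound list**

1 | anisole | COc1ccccc1 | starting material
2 | methyl 3-methylbut-2-enoate | COC(=O)C=C(C)C | starting material
3 | methyl 3-(4-methoxyphenyl)-3-methylbutanoate | COC(=O)CC(C)(C)c1ccc(OC)cc1 | intermediate
4 | 3-(4-methoxyphenyl)-3-methylbutanal | O=CCC(C)(C)c1ccc(OC)cc1 | intermediate
5 | (2S)-2-bromo-3-(4-methoxyphenyl)-3-methylbutanal (not isolated) | O=C[C@@H](Br)C(C)(C)c1ccc(OC)cc1 | intermediate
6 | (2S)-2-bromo-3-(4-methoxyphenyl)-3-methylbutan-1-ol | OC[C@@H](Br)C(C)(C)c1ccc(OC)cc1 | intermediate
7 | (2S)-2-bromo-3-(4-methoxyphenyl)-3-methylbutyl trifluoromethanesulfonate | O=S(=O)(OC[C@@H](Br)C(C)(C)c1ccc(OC)cc1)C(F)(F)F | intermediate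
8 | propyne | CC#C | starting material
9 | 1-[(3R)-3-bromo-2-methylhept-6-yn-2-yl]-4-methoxybenzene (not isolated) | C#CCC[C@@H](Br)C(C)(C)c1ccc(OC)cc1 | intermediate
10 | (10R)-10-bromo-11,11-dimethyl-7-methylidenespiro[5.5]undeca-1,4-dien-3-one | C=C1CC[C@@H](Br)C(C)(C)C12C=CC(=O)C=C2 | intermediate
11 | (6S,10R)-10-bromo-11,11-dimethyl-7-methylidenespiro[5.5]undec-1-en-3-one | C=C1CC[C@@H](Br)C(C)(C)[C@@]12C=CC(=O)CC2 | intermediate
12 | (6S,10R)-10-bromo-3-[(Z)-bromomethylidene]-11,11-dimethyl-7-methylidenespiro[5.5]undec-1-ene | C=C1CC[C@@H](Br)C(C)(C)[C@@]12C=C/C(=C\Br)CC2 | target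

**Count and risks**

Total steps: 7. Longest linear sequence: 7 steps (1 and 2 to 12); propyne 8 enters in step 5.

Steps most likely to fail:

Step 5. The risk is that the strongly basic dianion causes elimination, or attacks bromine, when it meets the β-bromo triflate, so that the C8–C9 bond is not formed cleanly. The fallback sets out from 7 and brings the three carbons in as an allyl group by a copper-catalysed Grignard coupling (CH2=CHCH2MgCl, Li2CuCl4 cat., THF, −78 °C), which should give 1-[(3R)-3-bromo-2-methylhept-6-en-2-yl]-4-methoxybenzene F1. Lemieux–Johnson cleavage (OsO4 cat., NaIO4, 2,6-lutidine, dioxane/H2O) should give (4R)-4-bromo-5-(4-methoxyphenyl)-5-methylhexanal F2. Seyferth–Gilbert homologation with dimethyl (1-diazo-2-oxopropyl)phosphonate (K2CO3, MeOH, 0 °C) should then give alkyne 9, now isolated, which comes back to the route at 9 and is closed to 10 by the gold-catalysed half of step 5.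

Step 6. The risk is poor discrimination between the two enone arms, or no turnover of the bulky spirodienone in the active site. The fallback sets out from 10 and uses an achiral hydride, [(Ph3P)CuH]6 (one hydride per molecule of 10, toluene, −20 °C, then hydrolysis), which should reduce either arm and give 11 together with its C6 epimer (6R,10R)-10-bromo-11,11-dimethyl-7-methylidenespiro[5.5]undec-1-en-3-one F3. Because C10 is fixed the two are diastereomers and should be separable on silica. The route is rejoined at 11, and F3 is returned to 10 by dehydrogenation with IBX (DMSO, 70 °C), which can only act on the one saturated α-carbon.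

Step 7. The risk is poor control of the C3=C15 geometry, with bromine placed mainly cis to C4. The fallback sets out from 11 and makes the dibromoalkene (CBr4, PPh3, toluene, 80 °C), (6S,10R)-10-bromo-3-(dibromomethylidene)-11,11-dimethyl-7-methylidenespiro[5.5]undec-1-ene F4. Hydrogenolysis of one vinylic bromide (Pd(PPh3)4 cat., Bu3SnH, toluene, 23 °C) then follows. Palladium inserts into the more exposed C–Br bond, which is the position the Wittig reaction would have favoured, so the bromine that remains is on the other side; this sequence is therefore stereocomplementary to step 7 and comes back to the route at 12.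

**Further compounds**

F1 | step 5 | 1-[(3R)-3-bromo-2-methylhept-6-en-2-yl]-4-methoxybenzene | C=CCC[C@@H](Br)C(C)(C)c1ccc(OC)cc1
F2 | step 5 | (4R)-4-bromo-5-(4-methoxyphenyl)-5-methylhexanal | O=CCC[C@@H](Br)C(C)(C)c1ccc(OC)cc1
F3 | step 6 | (6R,10R)-10-bromo-11,11-dimethyl-7-methylidenespiro[5.5]undec-1-en-3-one | C=C1CC[C@@H](Br)C(C)(C)[C@]12C=CC(=O)CC2
F4 | step 7 | (6S,10R)-10-bromo-3-(dibromomethylidene)-11,11-dimethyl-7-methylidenespiro[5.5]undec-1-ene | C=C1CC[C@@H](Br)C(C)(C)[C@@]12C=CC(=C(Br)Br)CC2
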